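**Retrosynthetic overview**

1. Both indole rings are bought intact (indole-3-carbonitrile and 6-bromoindole); the imidazole is the only ring made, and it is made last.
2. Key disconnection: the bond between C3 of the 6-bromoindole and C4 of the imidazole. It is formed by aza-Friedel–Crafts attack of 6-bromoindole on the complete 2-(indol-3-yl)imidazole half held at the glyoxal oxidation level (the 4,5-diol). That diol is assembled in the same pot from indole-3-carboxamidine and glyoxal, and two dehydrations then deliver the aromatic ring (three components, one operation).
3. Enabling feature: in the imidazole ring, C4 and C5 are each bonded to one nitrogen of the N1–C2–N3 amidine unit, and C5 carries only H. The C4–C5 unit is therefore glyoxal in disguise: in the 4,5-diol each carbon is an N,O-hemiaminal (a latent N-amidino iminium ion). The first OH is the leaving group for C–C bond formation and the second is a traceless leaving group for aromatization. The partner atom, indole C3, is the β-carbon of the N1–C2=C3 enamine of the pyrrole ring.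
4. The amidine comes from indole-3-carbonitrile via the amidoxime and O-acetylation/hydrogenolysis.

Key step: step 3

Assumption: the target is achiral (no stereocentre, fully aromatic), so no stereocontrol is required; the two imidazole N–H tautomers are one compound.

**Route**

Step 1
Reactants: 1 1H-indole-3-carbonitrile
Product: 2 (Z)-N'-hydroxy-1H-indole-3-carboximidamide
Conditions: NH2OH (50% aq., 3 equiv), EtOH, 80 °C
Reagents that add atoms: hydroxylamine, NO
Why: Amidoxime formation by nucleophilic addition of the α-effect nucleophile hydroxylamine to the nitrile should proceed even on this electron-rich, vinylogous cyanamide-type nitrile, and the free indole N–H does not interfere.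

Step 2
Reactants: 2 (Z)-N'-hydroxy-1H-indole-3-carboximidamide
Product: 4 1H-indole-3-carboximidamide hydrochloride, via O-acetyl amidoxime 3 (not isolated)
Conditions: Ac2O (1.2 equiv), AcOH, rt; then H2 (1 atm), 10% Pd/C, rt; then HCl (4 M in dioxane), Et2O
Reagents that add atoms: acetic anhydride, CC(=O)OC(C)=O (acetyl group of 3 only, lost again in this step); hydrogen chloride, Cl
Why: O-Acetylation weakens the N–O bond so that Pd-catalysed hydrogenolysis of the O-acyl amidoxime (reductive N–O cleavage to the amidine) should run at room temperature and 1 atm, where the indole ring is not reduced, and HCl then fixes the strongly basic amidine as its storable hydrochloride.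

Step 3
Reactants: 4 1H-indole-3-carboximidamide hydrochloride, 5 glyoxal, 6 6-bromo-1H-indole
Product: 9 nortopsentin C, via dihydroxyimidazoline 7 (not isolated), via hydroxyimidazoline 8 (not isolated)
Conditions: 4, NaOH (1.0 equiv), 5 (40% aq., 1.0 equiv), EtOH/H2O, 0 °C → rt; then 6 (1.5 equiv), AcOH/HFIP (1:4), 50 °C
Reagents that add atoms: none
Why: Proposed new method: the free amidine (from 4 and NaOH) adds with both nitrogens to the two aldehyde carbons of glyoxal to give the cyclic bis-hemiaminal 7, and in the acidic second stage one C–OH ionizes to a 4H-imidazolium (N-amidino iminium) ion that is captured by the enamine-like C3 of 6-bromoindole in an aza-Friedel–Crafts reaction (this forms the indole C3–imidazole C4 bond) to give 8, whose remaining hemiaminal OH then ionizes and whose now doubly activated C–H is lost to aromatize the imidazole. The closest known reaction type is the acid-catalysed α-amidoalkylation of electron-rich (hetero)arenes by 4,5-dihydroxyimidazolidin-2-ones (urea–glyoxal adducts), which likewise ends with loss of the second hydroxyl, combined with the known formation of 4,5-dihydroxyimidazolines from aryl amidines and glyoxal; what is new is the use of the amidine-derived bis-hemiaminal as the C-electrophile toward an indole. The only ring closed is the imidazole, by intermolecular N-addition to one C=O followed by 5-exo-trig addition of the second amidine nitrogen to the other C=O. No stereocentre is set: the sp3 carbons of 7 and 8 arise as diastereomer mixtures and are all erased by the final dehydration, the target being achiral. The step needs chemoselectivity for C-arylation over the acid-induced collapse of 7 to the imidazol-4-one (proton loss or 1,2-hydride shift in the same cation), which the excess of the π-nucleophile, the ionizing but weakly basic AcOH/HFIP medium and the moderate temperature are chosen to secure, and it needs mono-arylation, which fast aromatizing proton loss from the cation derived from 8 should secure over a second intermolecular attack. Site selectivity lies in the substrates: C3 of 6 is its innate nucleophilic position, the indole of 7 is blocked at C3 and deactivated by the amidinium group, and C4 and C5 of 7 are equivalent so that no regiochemical question arises.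

**Compound list**

1 | 1H-indole-3-carbonitrile | N#Cc1c[nH]c2ccccc12 | starting material
2 | (Z)-N'-hydroxy-1H-indole-3-carboximidamide (amidoxime, Z geometry expected) | N/C(=N\O)c1c[nH]c2ccccc12 | intermediate
3 | (Z)-N'-acetoxy-1H-indole-3-carboximidamide (O-acetyl amidoxime) | CC(=O)O/N=C(\N)c1c[nH]c2ccccc12 | intermediate (not isolated)
4 | 1H-indole-3-carboximidamide hydrochloride | Cl.NC(=N)c1c[nH]c2ccccc12 | intermediate
5 | glyoxal (ethanedial, 40% aqueous solution) | O=CC=O | starting material
6 | 6-bromo-1H-indole | Brc1ccc2cc[nH]c2c1 | starting material
7 | 2-(1H-indol-3-yl)-4,5-dihydro-1H-imidazole-4,5-diol (diastereomer mixture, racemic; both centres erased in the same step) | OC1NC(c2c[nH]c3ccccc23)=NC1O | intermediate (not isolated)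
8 | 5-(6-bromo-1H-indol-3-yl)-2-(1H-indol-3-yl)-4,5-dihydro-1H-imidazol-4-ol (diastereomer mixture, racemic; both centres erased in the same step) | OC1NC(c2c[nH]c3ccccc23)=NC1c1c[nH]c2cc(Br)ccc12 | intermediate (not isolated)
9 | nortopsentin C, 4-(6-bromo-1H-indol-3-yl)-2-(1H-indol-3-yl)-1H-imidazole | Brc1ccc2c(-c3c[nH]c(-c4c[nH]c5ccccc45)n3)c[nH]c2c1 | target

**Step count and risks**

Total step count: 3. Longest linear sequence: 3 steps (1 → 2 → 4 → 9).

Steps most likely to fail:

Step 3 (proposed new method). The bis-hemiaminal may collapse to the imidazol-4-one by proton loss or 1,2-hydride shift faster than the iminium ion is captured by the indole. Alternatively, the hemiaminal may revert and release glyoxal, which would then be indolylated twice. The fallback is the classical amidine/α-haloketone imidazole synthesis, in which the indole–C bond is made first by acylation. It sets out from 6: Friedel–Crafts acylation with chloroacetyl chloride (Et2AlCl, CH2Cl2, 0 °C) should give 1-(6-bromo-1H-indol-3-yl)-2-chloroethan-1-one F1. Condensation of this chloroketone with the amidine hydrochloride 4 (KHCO3, THF/H2O, reflux) should then close the imidazole ring and come back to the route at 9.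

Step 2. The indole C2=C3 bond may be over-reduced under acidic hydrogenation, or the O-acetyl amidoxime may cyclodehydrate to the 5-methyl-1,2,4-oxadiazole before the N–O bond is cleaved. The fallback is non-reductive and runs through the thioimidate. It sets out from 1: addition of hydrogen sulfide (NaSH, MgCl2, DMF, rt to 60 °C) should give 1H-indole-3-carbothioamide F2. S-Methylation (MeI, acetone, rt) should give methyl 1H-indole-3-carbimidothioate hydroiodide F3. Ammonolysis (NH3, 7 M in MeOH, rt), liberation of the free amidine with NaOH (1 equiv) and treatment with HCl in dioxane should come back to the route at 4.

Step 1. Addition of hydroxylamine to the push–pull nitrile may stall, or hydrolysis to the primary amide may compete. The fallback activates the nitrile with a Lewis acid instead of relying on a more nucleophilic amine. It sets out from 1: treatment with amino(chloro)methylaluminium (from AlMe3 and NH4Cl, 4 equiv, toluene, 80 °C), quenching on silica gel/MeOH and treatment with HCl should give the amidine hydrochloride directly and come back to the route at 4, which also makes step 2 unnecessary. This fallback makes no new compound (F0).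

**Further compounds**

F1 | step 3 | 1-(6-bromo-1H-indol-3-yl)-2-chloroethan-1-one | O=C(CCl)c1c[nH]c2cc(Br)ccc12
F2 | step 2 | 1H-indole-3-carbothioamide | NC(=S)c1c[nH]c2ccccc12
F3 | step 2 | methyl 1H-indole-3-carbimidothioate hydroiodide | I.CSC(=N)c1c[nH]c2ccccc12
F0 | step 1 | none | none
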